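0.0523 /h is the slope to work from, in reply to the quick question and the hunch that ash ends highest. In the summer run, ln(target) falls at this rate from 0.667 h to 2.50 h, while [substrate] reads 0.2% and then 0%. This reading is the ageing constant, an apparent first-order rate constant for the loss of target once formed.

| flask | substrate | enzyme | remark | time |
|---|---|---|---|---|
| summer | 28 mM | 2.7 µM | run made earlier |  |
| dawn | 28 mM | 1.4 µM | run made earlier |  |
| noon | 28 mM | 5.4 µM | run made earlier |  |
| winter | 56 mM | 2.7 µM | run made earlier |  |
| elm | 28 mM | 2.7 µM | one stirred flow tank at steady state, fed with the mixture as stated, mean residence time 4.0 h |  |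
| maple | 28 mM | 2.7 µM | a closed flask charged with all of it at once and left for 4.0 h | 4.0 h |
| ash | 28 mM (fed, over 3.20 h) | 2.7 µM | all but substrate at the start; substrate goes in evenly over 3.20 h, the run ends at 4.0 h | 4.0 h |

- summer (time / h: target / %, substrate / %): 0.200: 50.7, 48.9; 0.333: 81.7, 16.4; 0.667: 96.3, 0.2; 1.33: 93.4, 0; 2.50: 87.5, 0
- dawn (time / h: target / %, substrate / %): 0.500: 65.7, 34.3; 1.00: 96.8, 0; 1.33: 94.4, 0; 2.00: 89.5, 0.5; 2.50: 88.1, 0
- noon (time / h: target / %, substrate / %): 0.500: 96.3, 0.2; 1.00: 93.8, 0.9; 1.33: 92.6, 0; 2.00: 89.6, 0.3; 2.50: 86.3, 0
- winter (time / h: target / %, substrate / %): 0.200: 25.5, 73.5; 0.667: 84.2, 14.2; 1.00: 96.7, 0; 1.50: 93.7, 0; 2.50: 88.2, 0.1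

(standard deviation of a reading: 0.5 percentage points)

- the set-up with the highest amount of target at the outlet or at the end, in percent of the substrate put in ("none" if the first two lie within 2 percentage points) (elm / maple / ash / none)
- amount of target at the outlet or at the end, in percent of the substrate put in, elm
- amount of target at the outlet or at the end, in percent of the substrate put in, maple
- amount of target at the outlet or at the end, in percent of the substrate put in, ash

- the stated concentrations are those of everything mixed, before any reaction; amounts are the same in each set-up
- what was read earlier has a scatter of 0.5 percentage points, one standard deviation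
- the feed brings no volume worth counting
- the earlier runs were made in a closed, stirred flask

Early in the summer run, [substrate] falls at 68.4 mM/h. The ash feed of 8.75 mM/h lies below that, so target in ash forms about as fast as substrate enters. Its mean age at the end is then 2.40 h, and the surviving share is exp(−k × age), or 88.2%.

Maple converts its charge early, at a mean time of 0.205 h, and so gives 82.0%. Elm's outlet follows the tank balance 1/(1 + kτ), which gives 82.7%. My reckoning therefore puts ash first.

The forecast reads 80.5% for elm, 79.6% for maple and 86.7% for ash, with ash best: “Ash wins, assuming the enzyme survives”. It takes k≈0.06/h, and its ash figure is lower than mine.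

The flasks give 82.9% for elm, 80.7% for maple and 87.0% for ash, so ash leads.

    substrate + enzyme → target + enzyme, rate k1*[substrate]*[enzyme]/(1 + ([substrate]/Km1)) (0.942 mM, k = 8190 /M/s)
    target ⇌ isomer of the product (K = 0.913, k = 1.81 × 10⁻⁵ /s)

Ash at 4.0 h reads 87.0%, less than the 88.2% reckoned from the ageing constant 0.0523 /h. The neighbouring flask is ash read at 10 h. Its mean age is 8.40 h, and the ageing constant gives 64.5%. That flask reads 67.6%, more than the reckoning. It holds 32.4% isomer of the product beside 67.6% target.

(Readings and results were generated by integration with made-up constants, and the scatter is random.)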